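## Structural features

The target is a cembrane-type diterpenoid: a 14-membered carbocycle (C1–C14) bridged across C1 and C3 by a six-membered lactone (C15, C17(=O), O, C3, C2, C1). The ring carries a trans-trisubstituted oxirane at C11/C12, a tertiary carbinol at C4, an (E)-C6=C7 olefin and a tertiary allylic hydroperoxide at C8. There are seven stereocentres (1R, 3R, 4S, 8S, 11S, 12S, 15S). The neighbouring pairs are C3/C4 (secondary C–O next to tertiary C–O), C11/C12 (the oxirane) and C15/C1 at the lactone fusion, whereas C8 stands alone. The fragile groups are the hydroperoxide (reduction, acid- or base-induced cleavage), the trisubstituted epoxide (acid, transannular attack by a ring olefin) and the epimerisable C15 next to the carbonyl. The real difficulty is selective oxygenation of a flexible ring: four C–O stereocentres at C3, C4, C11 and C12 plus the isolated C8–OOH. The key step exploits the fact that C3/C4 and C11/C12 each map onto an (E)-allylic alcohol (C5–OH with C3=C4, C10–OH with C11=C12), whose carbinol carbons are also the points where the missing C6–C9 unit must be attached. C1 with its three-carbon branch is the stereocentre of (R)-limonene. Because the lactone oxygen can enter at C3 by opening a 3,4-epoxide with inversion, both olefins need oxygen on the same enantioface, so one chiral catalyst can serve both ends.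

## Logic of the disconnections

**33 to 32.** The C8–O bond is cut and hydrogen is returned to C6, which makes 33 the ene adduct of singlet oxygen with the (E)-C7=C8 olefin of 32. The hydroperoxide is too labile to carry through any other step, so it comes last. The gain is one stereocentre and the most sensitive group. The demand is that oxygen adds at C8 on the correct face and takes hydrogen from C6, not from the C8 methyl.

**32 to 26 (through 31, 30, 28).** C15 is allowed to form as a mixture and is set by equilibration of 31. The lactone O–C3 bond is cut with inversion, which reveals the 3,4-epoxide and a C17 acid in 30. The acid goes back through 28 to the isopropenyl group of 26. This removes the lactone ring and two stereochemical problems (C15 by thermodynamics, C3 by inversion). The forward demands are 6-exo attack at C3 rather than 7-endo at C4, survival of the second epoxide and the ring olefin, and hydroboration of the 1,1-disubstituted olefin only.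

**26 to 23 (through 25, 24).** The ring bond C9–C10 is cut. C10 is the carbinol carbon of an epoxy alcohol and becomes a strong electrophile as its triflate; C9 is allylic, so a sulfone makes it a carbanion. The macrocycle becomes an open chain. The demands are high dilution and removal of the sulfone without moving the C7=C8 double bond.

**23 to 13 + 17 (through 22, 21, 20, 19, 18).** The C5–C6 bond is cut with the same polarity: C5 is the carbinol carbon of the other epoxy alcohol, C6 the α-carbon of an allylic sulfone. The C9 oxygen of the linchpin is exchanged for chloride and then sulfone only after the C6 sulfone has been removed, because a 1,4-disulfonyl-2-ene would eliminate to a diene on reduction. The demand on this stage is that the two carbinol ends of 12 be told apart, which is the weak point of a two-directional epoxidation and is handled by the site-selective silylation that gives 13.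

**17 to 14 (through 16, 15).** The linchpin is cut at C–S and at the allylic C–O, back to prenyl acetate. Sulfonylation comes before allylic oxidation, so the olefin geometry is fixed by the oxidation alone.

**13 to 9 (through 12).** After the protecting group is removed, four C–O bonds are cut at once: both oxiranes of 12 come from the two (E)-allylic alcohols of 9. This is the strategic simplification: four stereocentres are traded for two olefin geometries. The CIP descriptors were re-derived: 9 is 1R,E,E and 12 is 1R,3S,4S,11S,12S, which is what (2R,3R)-tartrate must deliver at both olefins. The demands are full conversion at both ends and no reaction at the isopropenyl group.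

**9 to 4 + 5 + 7 (through 8, 6).** The C3=C4 and C11=C12 bonds are cut to an aldehyde and a methyl ketone, and C5 and C10 become ester carbons. The aldehyde reacts first, so the two olefinations are ordered by reactivity alone. The demand is (E) geometry at both olefins, which is secure at C3=C4 and needs isomer removal at C11=C12.

**4 to 1 (through 3, 2).** C3 and C12 are reconnected as the ring olefin of 1. Cleavage by epoxidation and periodate is used instead of direct ozonolysis so that the isopropenyl group is not at risk.

## Other disconnections considered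

**Alternative 1: sulfone closure at C10.** The cut is C9–C10 of a macrocycle that already holds the lactone. In the forward step LiN(SiMe3)2 deprotonates the C9 allylic sulfone of the open-chain epoxy triflate A2, and the carbanion displaces the C10 triflate to give the macrocyclic lactone sulfone A1. In its favour: a fast SN2 on a primary epoxy triflate, and every stereocentre already in place when the ring closes. Against it here: A2 needs its two epoxy alcohol ends made at different times, so two separate asymmetric epoxidations; the base meets an enolisable lactone; and the sulfone must later leave an allyl unit whose two termini are both secondary.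

- On structure: the chosen plan makes the same bond in the same way (step 16), so on the ring closure the two are equal. The chosen plan closes before the lactone exists, which is the safer substrate for a strong base.
- On mechanism: identical carbanion chemistry.
- On step economy: the alternative spends one more epoxidation operation, but its two ends are different from the start and need no site-selective protection. On that point it is better than the chosen plan (step 7).

**Alternative 2: Nozaki–Hiyama–Kishi closure at C13–C14.** The cut is C13–C14. CrCl2 with catalytic NiCl2 turns the (E)-vinyl iodide of the epoxy aldehyde A4 into an alkenylchromium species that adds to the C13 aldehyde and gives the 14-membered allylic alcohol A3. A later Ireland–Claisen rearrangement of the C13 propionate would build the C1–C15 bond. In its favour: divalent chromium tolerates epoxides and acetals; no auxiliary has to be removed afterwards, which is better than any sulfone route; the C3/C4 oxygens are carried with the final configuration and need no inversion; and the Claisen step could set C1 and C15 together, which is equal to or better than equilibration at C15. Against it here: the C13 configuration rests on facial selectivity at an α-quaternary epoxy aldehyde inside a forming macrocycle; the Claisen transition state is constrained by the ring; the new C13=C14 olefin must be reduced in the presence of C7=C8; and C1 is no longer supplied by limonene.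

- On structure: more centres to create by separate asymmetric reactions.
- On mechanism: less predictable stereocontrol.
- On step economy: longer than the chosen plan.

**Alternative 3: Claisen ring contraction.** The cut is C1–C2. Heating the 16-membered 2-methylene oxacycle A6 (drawn with an (E)-C15=C1 olefin) moves the allyl vinyl ether through a [3,3] shift to the 14-membered C3 ketone A5, which carries the C1 isopropenyl group. In its favour: the carbocycle comes from an easier macrolactonisation, with no high-dilution carbanion step and no auxiliary. On that point it is better than the chosen plan. Against it here: the C1 configuration depends on chair or boat preference in a large ring; methylenation of the lactone (Cp2TiMe2) must spare the epoxide; and the C3 ketone next to quaternary C4 must then be reduced to the (3R)-alcohol, whereas the chosen plan obtains C3 and C4 from the epoxidation and C1 from limonene.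

- On structure: the intermediate is comparable to 26.
- On mechanism: pericyclic and clean, but with open stereochemical questions at C1 and C3.
- On step economy: about equal.

Key step: step 6

Remark on the chemistry: (15S) is taken to be the thermodynamically preferred lactone epimer (C15 methyl trans to the C1 ring bond, all three lactone substituents pseudo-equatorial), so the equilibration in step 20 should converge on it; atom numbers are those of the target throughout.

## Route

Step 1
Reactants: 1 (R)-(+)-limonene
Product: 2 (4R)-limonene 1,2-oxide (cis/trans mixture)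
Conditions: mCPBA, NaHCO3, CH2Cl2, 0 °C
Reagents that add atoms: 3-chloroperoxybenzoic acid, OOC(=O)c1cccc(Cl)c1
Why: Prilezhaev epoxidation; the peracid prefers the more electron-rich trisubstituted ring olefin over the isopropenyl group, and the epoxide diastereomers converge in step 2.

Step 2
Reactants: 2 (4R)-limonene 1,2-oxide
Product: 4 (3R)-6-oxo-3-(prop-1-en-2-yl)heptanal, via limonene-1,2-diol 3 (not isolated)
Conditions: H5IO6, THF/H2O, 0 °C → rt
Reagents that add atoms: water, O
Why: Acid-assisted hydrolysis of the epoxide to the trans-diol, then Malaprade glycol cleavage; C1 (target numbering) is untouched and the isopropenyl group is inert to periodate.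

Step 3
Reactants: 4 (3R)-6-oxo-3-(prop-1-en-2-yl)heptanal; 5 triethyl 2-phosphonopropionate
Product: 6 ethyl (2E,5R)-2-methyl-8-oxo-5-(prop-1-en-2-yl)non-2-enoate
Conditions: LiCl, DBU, MeCN, 0 °C → rt
Reagents that add atoms: none
Why: Horner–Wadsworth–Emmons olefination under Masamune–Roush conditions; the stabilised phosphonate reacts with the aldehyde only, and the α-methyl phosphonate gives the (E)-trisubstituted enoate (C3=C4) by reversible addition and syn elimination.

Step 4
Reactants: 6 keto enoate; 7 triethyl phosphonoacetate
Product: 8 diethyl (2E,5R,8E)-2,8-dimethyl-5-(prop-1-en-2-yl)deca-2,8-dienedioate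
Conditions: NaH, THF, 0 → 50 °C; (8Z)-isomer removed by chromatography
Reagents that add atoms: none
Why: Horner–Wadsworth–Emmons olefination of the methyl ketone; the ester ends up trans to the larger CH2 substituent in the major isomer (C11=C12), and the minor (Z)-isomer is removed here or, if needed, at the diol stage.

Step 5
Reactants: 8 (E,E)-diester
Product: 9 (2E,5R,8E)-2,8-dimethyl-5-(prop-1-en-2-yl)deca-2,8-diene-1,10-diol
Conditions: i-Bu2AlH, CH2Cl2, −78 → 0 °C; Rochelle salt
Reagents that add atoms: none
Why: 1,2-Reduction of both enoates to the allylic alcohols by the aluminium hydride; olefin geometry and the isopropenyl group are unaffected.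

Step 6
Reactants: 9 bis-allylic alcohol
Product: 12 (1R,3S,4S,11S,12S)-bis-epoxy diol, via 3,4-mono-epoxide 10 (not isolated), via 11,12-mono-epoxide 11 (not isolated)
Conditions: Ti(OiPr)4 (0.3 equiv), L-(+)-diethyl tartrate (0.36 equiv), t-BuOOH (4 equiv), 4 Å MS, CH2Cl2, −20 °C
Reagents that add atoms: tert-butyl hydroperoxide, CC(C)(C)OO
Why: Each allylic hydroxyl exchanges onto the titanium tartrate complex as its alkoxide, t-BuOOH binds to the same metal, and its distal oxygen is passed to the coordinated olefin in a concerted transition state; the closest known reaction type is the Sharpless asymmetric epoxidation, run here at both ends of one molecule. Both oxiranes (C3–O–C4 and C11–O–C12) close by this concerted oxygen transfer onto the olefin face, so the (E) geometry is kept and each epoxide is trans. The (2R,3R)-tartrate delivers oxygen to the same enantioface of every allylic alcohol, which gives 3S,4S at the 2-methyl allylic alcohol and 11S,12S at the geraniol-type one, so all four centres are set by the reagent. C3 is made with the configuration opposite to the target on purpose, because step 19 inverts it. Only hydroxyl-bound olefins react, so the isopropenyl group stays. C1 is homoallylic to one olefin and more remote from the other and should not override the catalyst. The mono-epoxides 10 and 11 are expected to form and react on, and since the two events are independent, a minor-face error at either end ends up in a separable diastereomer. Sub-stoichiometric titanium and molecular sieves limit titanium-assisted opening at the tertiary C12.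

Step 7
Reactants: 12 bis-epoxy diol
Product: 13 C10 tert-butyldiphenylsilyl ether of 12 (C5–OH free)
Conditions: TBDPSCl (1.0 equiv), imidazole, CH2Cl2, −40 → −20 °C
Reagents that add atoms: tert-butyl(chloro)diphenylsilane, CC(C)(C)[Si](Cl)(c1ccccc1)c1ccccc1
Why: Silyl ether formation under steric control; the C10 carbinol is attached to a CH oxirane carbon and the C5 carbinol to a fully substituted one, so the bulky chloride should prefer C10, and the other silyl ethers can be returned to 12 with fluoride.

Step 8
Reactants: 14 prenyl acetate
Product: 15 prenyl phenyl sulfone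
Conditions: PhSO2Na, Pd(PPh3)4 (cat.), THF/MeOH, rt
Reagents that add atoms: sodium benzenesulfinate, [Na+].[O-]S(=O)c1ccccc1
Why: Tsuji–Trost allylic substitution with sulfinate as sulfur nucleophile; the π-allyl complex of zerovalent palladium is attacked at, or equilibrates to, the primary terminus, and the gem-dimethyl end excludes any E/Z question.

Step 9
Reactants: 15 prenyl phenyl sulfone
Product: 16 (2E)-2-methyl-4-(phenylsulfonyl)but-2-en-1-ol
Conditions: SeO2 (cat.), t-BuOOH, CH2Cl2, rt
Reagents that add atoms: tert-butyl hydroperoxide, CC(C)(C)OO
Why: Allylic oxidation by the ene reaction of SeO2 followed by a [2,3] shift; the (E)-methyl at the more substituted olefin carbon is oxidised, giving the (E)-allylic alcohol (future C9), while the CH2 next to the sulfone is deactivated.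

Step 10
Reactants: 16 hydroxy sulfone
Product: 17 tert-butyldimethylsilyl ether of 16 (C6–C9 linchpin)
Conditions: TBSCl, imidazole, DMF, rt
Reagents that add atoms: tert-butyl(chloro)dimethylsilane, CC(C)(C)[Si](C)(C)Cl
Why: Standard silylation of a primary allylic alcohol, so that only the sulfone α-carbon is deprotonated in step 11.

Step 11
Reactants: 13 C10 silyl ether; 17 linchpin sulfone
Product: 19 C5–C6 coupled sulfone (C6 epimers; C9–OTBS; C10–OTBDPS), via C5 triflate 18 (not isolated)
Conditions: 13: Tf2O, 2,6-lutidine, CH2Cl2, −78 °C, cold work-up; 17: n-BuLi, THF, −78 °C; then crude 18, −78 → −40 °C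
Reagents that add atoms: none
Why: Sulfone alkylation: the α-sulfonyl allyl carbanion displaces the primary epoxy triflate by SN2 at its α-carbon; the oxirane ties back the C4 substituents so the neopentyl-like C5 stays accessible, and both epoxides survive at low temperature. C6 forms as an inconsequential mixture.

Step 12
Reactants: 19 coupled sulfone
Product: 20 sulfonyl diol (C9–OH, C10–OH, C6–SO2Ph)
Conditions: Bu4NF, THF, 0 °C → rt
Reagents that add atoms: none
Why: Fluoride cleaves both silyl ethers; freeing the C9 hydroxyl before the reduction removes the silyloxide leaving group that could otherwise depart from the allyl anion in step 13.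

Step 13
Reactants: 20 sulfonyl diol
Product: 21 (7E)-seco diol (C9–OH, C10–OH)
Conditions: Na(Hg) (6%), Na2HPO4, MeOH/THF, −20 °C
Reagents that add atoms: none
Why: Reductive desulfonylation by electron transfer; the allyl anion should be protonated by methanol mainly at the less substituted C6 terminus, keeping the trisubstituted (E)-C7=C8 olefin, and buffered methanol leaves the epoxides alone.

Step 14
Reactants: 21 seco diol
Product: 22 C9 allylic chloride (C10–OH free)
Conditions: NCS, Me2S, CH2Cl2, −20 → 0 °C
Reagents that add atoms: N-chlorosuccinimide, ClN1C(=O)CCC1=O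
Why: Corey–Kim chlorination; the alkoxysulfonium salt collapses by SN2 chloride attack only at the activated allylic carbinol, without allylic transposition, and the C10 epoxy carbinol is returned unchanged.

Step 15
Reactants: 22 allylic chloride
Product: 23 C9 phenyl sulfone (C10–OH free)
Conditions: PhSO2Na, Bu4NI (cat.), DMF, rt
Reagents that add atoms: sodium benzenesulfinate, [Na+].[O-]S(=O)c1ccccc1
Why: SN2 S-alkylation of sulfinate by the primary allylic chloride; the second sulfone is introduced only after the first has gone, so no 1,4-disulfone arises.

Step 16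
Reactants: 23 C9 sulfone
Product: 25 14-membered C9 sulfone (C9 epimers), via C10 triflate 24 (not isolated)
Conditions: Tf2O, 2,6-lutidine, CH2Cl2, −78 °C, cold work-up; then LiN(SiMe3)2 (1.05 equiv), THF (0.002 M), −78 → −20 °C
Reagents that add atoms: none
Why: Intramolecular sulfone alkylation: the C9 carbanion displaces the C10 epoxy triflate and closes the 14-membered ring; high dilution and the very fast primary triflate favour closure over oligomerisation, and only a slight excess of base is used so that the product is not deprotonated next to the 11,12-epoxide.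

Step 17
Reactants: 25 macrocyclic sulfone
Product: 26 (1R,3S,4S,7E,11S,12S)-3,4:11,12-diepoxycembra-7,15(17)-diene
Conditions: Na(Hg) (6%), Na2HPO4, MeOH/THF, −20 °C
Reagents that add atoms: none
Why: Dissolving-metal desulfonylation as in step 13; protonation of the allyl anion at C9 restores the (E)-C7=C8 olefin, and the epoxides and the isopropenyl group are inert.

Step 18
Reactants: 26 diepoxy diene
Product: 28 C17 primary alcohol (C15 epimers), via B-alkyl-9-BBN adduct 27 (not isolated)
Conditions: 9-BBN, THF, 0 °C → rt; then H2O2, aq. NaOH, 0 °C
Reagents that add atoms: hydrogen peroxide, OO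
Why: Hydroboration–oxidation; 9-BBN adds anti-Markovnikov to the 1,1-disubstituted olefin much faster than to the trisubstituted ring olefin and does not open epoxides. C15 forms as a mixture that step 20 corrects.

Step 19
Reactants: 28 primary alcohol
Product: 31 hydroxy lactone (C15 epimers), via aldehyde 29 (not isolated), via epoxy acid 30 (not isolated)
Conditions: TEMPO (cat.), PhI(OAc)2, MeCN/H2O, rt; then PhMe, 40 °C
Reagents that add atoms: water, O
Why: Oxoammonium oxidation through the aldehyde hydrate to the acid; the 5,6-epoxy acid then lactonises by 6-exo-tet attack of the carboxyl oxygen on secondary C3 with inversion (3S to 3R), and the oxirane oxygen becomes the C4 hydroxyl. Attack at quaternary C4 (7-endo) or on the remote 11,12-epoxide is disfavoured.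

Step 20
Reactants: 31 hydroxy lactone (C15 mixture)
Product: 32 (15S)-hydroxy lactone with (E)-C7=C8 olefin
Conditions: DBU, PhMe, 80 °C
Reagents that add atoms: none
Why: Base-mediated epimerisation through the lactone enolate; thermodynamic control places the C15 methyl pseudo-equatorial, trans to the C1 ring bond.

Step 21
Reactants: 32 (15S)-hydroxy lactone
Product: 33 target hydroperoxide
Conditions: O2, hν (visible), tetraphenylporphyrin (cat.), CH2Cl2, −20 °C
Reagents that add atoms: dioxygen, O=O
Why: Schenck ene reaction; singlet oxygen adds suprafacially at C8 while taking an allylic hydrogen from C6, which moves the olefin to (E)-C6=C7. The cis effect directs abstraction to the more crowded side of the olefin (C6–H2 and the C8 methyl), and the face is set by the conformation of the bridged macrocycle.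

## Compound list

1 | (R)-(+)-limonene | CC1=CC[C@@H](CC1)C(C)=C | starting material
2 | (4R)-limonene 1,2-oxide, cis/trans mixture | CC(=C)[C@@H]1CCC2(C)OC2C1 | intermediate
3 | (4R)-limonene-1,2-diol, trans-diol mixture | CC(=C)[C@@H]1CCC(C)(O)C(O)C1 | intermediate (not isolated)
4 | (3R)-6-oxo-3-(prop-1-en-2-yl)heptanal | CC(=O)CC[C@H](CC=O)C(C)=C | intermediate
5 | triethyl 2-phosphonopropionate | CCOC(=O)C(C)P(=O)(OCC)OCC | starting material
6 | ethyl (2E,5R)-2-methyl-8-oxo-5-(prop-1-en-2-yl)non-2-enoate | CCOC(=O)/C(C)=C/C[C@@H](CCC(C)=O)C(C)=C | intermediate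
7 | triethyl phosphonoacetate | CCOC(=O)CP(=O)(OCC)OCC | starting material
8 | diethyl (2E,5R,8E)-2,8-dimethyl-5-(prop-1-en-2-yl)deca-2,8-dienedioate | CCOC(=O)/C(C)=C/C[C@@H](CC/C(C)=C/C(=O)OCC)C(C)=C | intermediate
9 | (2E,5R,8E)-2,8-dimethyl-5-(prop-1-en-2-yl)deca-2,8-diene-1,10-diol (C5–OH, C10–OH, 1R) | CC(=C)[C@@H](C/C=C(C)/CO)CC/C(C)=C/CO | intermediate
10 | (3S,4S)-3,4-mono-epoxide of 9 | CC(=C)[C@@H](C[C@@H]1O[C@@]1(C)CO)CC/C(C)=C/CO | intermediate (not isolated)
11 | (11S,12S)-11,12-mono-epoxide of 9 | CC(=C)[C@@H](C/C=C(C)/CO)CC[C@]1(C)O[C@H]1CO | intermediate (not isolated)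
12 | (1R,3S,4S,11S,12S)-3,4:11,12-bis-epoxy diol | CC(=C)[C@@H](C[C@@H]1O[C@@]1(C)CO)CC[C@]1(C)O[C@H]1CO | intermediate
13 | C10 tert-butyldiphenylsilyl ether of 12 | CC(=C)[C@@H](C[C@@H]1O[C@@]1(C)CO)CC[C@]1(C)O[C@H]1CO[Si](c1ccccc1)(c1ccccc1)C(C)(C)C | intermediate
14 | prenyl acetate | CC(C)=CCOC(C)=O | starting material
15 | prenyl phenyl sulfone | CC(C)=CCS(=O)(=O)c1ccccc1 | intermediate
16 | (2E)-2-methyl-4-(phenylsulfonyl)but-2-en-1-ol | OC/C(C)=C/CS(=O)(=O)c1ccccc1 | intermediate
17 | tert-butyldimethylsilyl ether of 16 | CC(C)(C)[Si](C)(C)OC/C(C)=C/CS(=O)(=O)c1ccccc1 | intermediate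
18 | C5 triflate of 13 | CC(=C)[C@@H](C[C@@H]1O[C@@]1(C)COS(=O)(=O)C(F)(F)F)CC[C@]1(C)O[C@H]1CO[Si](c1ccccc1)(c1ccccc1)C(C)(C)C | intermediate (not isolated)
19 | C5–C6 coupled C6 sulfone (C6 epimers), C9–OTBS, C10–OTBDPS | CC(=C)[C@@H](C[C@@H]1O[C@@]1(C)CC(/C=C(C)/CO[Si](C)(C)C(C)(C)C)S(=O)(=O)c1ccccc1)CC[C@]1(C)O[C@H]1CO[Si](c1ccccc1)(c1ccccc1)C(C)(C)C | intermediate
20 | C6 sulfonyl diol (C9–OH, C10–OH) | CC(=C)[C@@H](C[C@@H]1O[C@@]1(C)CC(/C=C(C)/CO)S(=O)(=O)c1ccccc1)CC[C@]1(C)O[C@H]1CO | intermediate
21 | (7E)-seco diol (C9–OH, C10–OH) | CC(=C)[C@@H](C[C@@H]1O[C@@]1(C)CC/C=C(C)/CO)CC[C@]1(C)O[C@H]1CO | intermediate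
22 | C9 allylic chloride, C10–OH | CC(=C)[C@@H](C[C@@H]1O[C@@]1(C)CC/C=C(C)/CCl)CC[C@]1(C)O[C@H]1CO | intermediate
23 | C9 phenyl sulfone, C10–OH | CC(=C)[C@@H](C[C@@H]1O[C@@]1(C)CC/C=C(C)/CS(=O)(=O)c1ccccc1)CC[C@]1(C)O[C@H]1CO | intermediate
24 | C10 triflate of 23 | CC(=C)[C@@H](C[C@@H]1O[C@@]1(C)CC/C=C(C)/CS(=O)(=O)c1ccccc1)CC[C@]1(C)O[C@H]1COS(=O)(=O)C(F)(F)F | intermediate (not isolated)
25 | 14-membered C9 phenyl sulfone (C9 epimers), C1 isopropenyl, 3,4- and 11,12-epoxides, (7E) | CC(=C)[C@H]1C[C@@H]2O[C@@]2(C)CC/C=C(C)/C(S(=O)(=O)c2ccccc2)C[C@@H]2O[C@@]2(C)CC1 | intermediate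
26 | (1R,3S,4S,7E,11S,12S)-3,4:11,12-diepoxycembra-7,15(17)-diene | CC(=C)[C@H]1C[C@@H]2O[C@@]2(C)CC/C=C(C)/CC[C@@H]2O[C@@]2(C)CC1 | intermediate
27 | B-(C17-alkyl)-9-borabicyclo[3.3.1]nonane adduct of 26 (C15 epimers) | CC(CB1C2CCCC1CCC2)[C@H]1C[C@@H]2O[C@@]2(C)CC/C=C(C)/CC[C@@H]2O[C@@]2(C)CC1 | intermediate (not isolated)
28 | C17 primary alcohol (C15 epimers) | CC(CO)[C@H]1C[C@@H]2O[C@@]2(C)CC/C=C(C)/CC[C@@H]2O[C@@]2(C)CC1 | intermediate
29 | C17 aldehyde (C15 epimers) | CC(C=O)[C@H]1C[C@@H]2O[C@@]2(C)CC/C=C(C)/CC[C@@H]2O[C@@]2(C)CC1 | intermediate (not isolated)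
30 | C17 carboxylic acid, 3,4-epoxide intact (C15 epimers) | CC(C(=O)O)[C@H]1C[C@@H]2O[C@@]2(C)CC/C=C(C)/CC[C@@H]2O[C@@]2(C)CC1 | intermediate (not isolated)
31 | (1R,3R,4S,7E,11S,12S)-hydroxy lactone, C15 epimers | CC1C(=O)O[C@@H]2C[C@H]1CC[C@]1(C)O[C@H]1CC/C(C)=C/CC[C@]2(C)O | intermediate
32 | (1R,3R,4S,7E,11S,12S,15S)-hydroxy lactone | C[C@@H]1C(=O)O[C@@H]2C[C@H]1CC[C@]1(C)O[C@H]1CC/C(C)=C/CC[C@]2(C)O | intermediate
33 | target, (1R,3R,4S,6E,8S,11S,12S,15S)-8-hydroperoxide | C[C@@H]1C(=O)O[C@@H]2C[C@H]1CC[C@]1(C)O[C@H]1CC[C@](C)(OO)/C=C/C[C@]2(C)O | target

## Step count and least certain steps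

Total: 21 steps. Longest linear sequence: 18 steps (steps 1–7 and 11–21); the linchpin branch (steps 8–10) joins at step 11.

**Step 6 (key step).** The second olefin may be epoxidised incompletely, or facial selectivity may erode if the diol bridges titanium centres into less selective aggregates; titanium-assisted solvolysis at the tertiary C12 is a further risk. Fallback: from 9, both allylic alcohols are epoxidised with a different catalyst family, VO(OiPr)3 with a C2-symmetric chiral bishydroxamic acid ligand and aqueous t-BuOOH in toluene at 0 °C. The ligand enantiomer is chosen for the same (S,S) sense at both olefins, and the system is less Lewis acidic toward the product. It returns to 12 and makes no new compound (F0).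

**Step 7.** Site discrimination may be poor, because the two carbinols differ by one methyl group on the adjacent oxirane carbon and silylation at C5 can compete. Fallback: from 12, enzymatic acylation (Candida antarctica lipase B, vinyl acetate, t-BuOMe) should select the less hindered carbinol and give the C10 mono-acetate F1. Its C5 triflate F2 is made and coupled with lithiated 17 at −78 °C, where the triflate outruns the acetate, to give the coupled acetate F3. K2CO3 in MeOH then gives the C10 alcohol F4, and Bu4NF returns the route to 20.

**Step 16.** Intermolecular alkylation may compete with ring closure, the labile triflate may decompose before closure, or the product may be deprotonated at C9 and open the neighbouring epoxide by 3-exo attack. Fallback: from 23, I2, PPh3 and imidazole give the stable C10 epoxy iodide F5, which can be added slowly to KN(SiMe3)2 and 18-crown-6 in THF at high dilution; the route is rejoined at 25.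

**Step 17.** The allyl anion from 25 has two secondary termini, so protonation at C7 instead of C9 would move the olefin to C8=C9, and the olefin geometry may scramble. Fallback: from 25 the sulfone is carried through the chemistry of steps 18 and 19, via the borane adduct F6, the C17 alcohol F7, the aldehyde F8 and the acid F9 to the sulfonyl lactone F10. The sulfone is then removed with Na(Hg) and Na2HPO4 in MeOH/THF from this conformationally restrained bridged lactone, where the two allyl termini are less alike and isomers are easier to separate; the route is rejoined at 31.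

**Step 21.** Hydrogen may be taken from the C8 methyl, giving a C7 hydroperoxide with an exocyclic olefin; oxygen may approach the wrong face (C8 epimer); and the product may undergo Hock-type cleavage on long irradiation. Fallback: from 32, TESOTf and 2,6-lutidine give the C4 triethylsilyl ether F11, whose ring conformation and face exposure differ because the transannular hydroxyl is masked. Photooxygenation gives the silylated hydroperoxide F12, and HF·pyridine in THF returns the route to 33.

## Further compounds

F0 | step 6 | none | none
F1 | step 7 | C10 mono-acetate of 12 | CC(=C)[C@@H](C[C@@H]1O[C@@]1(C)CO)CC[C@]1(C)O[C@H]1COC(C)=O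
F2 | step 7 | C5 triflate of F1 | CC(=C)[C@@H](C[C@@H]1O[C@@]1(C)COS(=O)(=O)C(F)(F)F)CC[C@]1(C)O[C@H]1COC(C)=O
F3 | step 7 | coupled C6 sulfone with C9–OTBS and C10 acetate (C6 epimers) | CC(=C)[C@@H](C[C@@H]1O[C@@]1(C)CC(/C=C(C)/CO[Si](C)(C)C(C)(C)C)S(=O)(=O)c1ccccc1)CC[C@]1(C)O[C@H]1COC(C)=O
F4 | step 7 | coupled C6 sulfone with C9–OTBS and C10–OH (C6 epimers) | CC(=C)[C@@H](C[C@@H]1O[C@@]1(C)CC(/C=C(C)/CO[Si](C)(C)C(C)(C)C)S(=O)(=O)c1ccccc1)CC[C@]1(C)O[C@H]1CO
F5 | step 16 | C10 epoxy iodide of 23 | CC(=C)[C@@H](C[C@@H]1O[C@@]1(C)CC/C=C(C)/CS(=O)(=O)c1ccccc1)CC[C@]1(C)O[C@H]1CI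
F6 | step 17 | B-(C17-alkyl)-9-borabicyclo[3.3.1]nonane adduct of 25 | CC(CB1C2CCCC1CCC2)[C@H]1C[C@@H]2O[C@@]2(C)CC/C=C(C)/C(S(=O)(=O)c2ccccc2)C[C@@H]2O[C@@]2(C)CC1
F7 | step 17 | C17 alcohol with C9 sulfone | CC(CO)[C@H]1C[C@@H]2O[C@@]2(C)CC/C=C(C)/C(S(=O)(=O)c2ccccc2)C[C@@H]2O[C@@]2(C)CC1
F8 | step 17 | C17 aldehyde with C9 sulfone | CC(C=O)[C@H]1C[C@@H]2O[C@@]2(C)CC/C=C(C)/C(S(=O)(=O)c2ccccc2)C[C@@H]2O[C@@]2(C)CC1
F9 | step 17 | C17 acid with C9 sulfone | CC(C(=O)O)[C@H]1C[C@@H]2O[C@@]2(C)CC/C=C(C)/C(S(=O)(=O)c2ccccc2)C[C@@H]2O[C@@]2(C)CC1
F10 | step 17 | hydroxy lactone with C9 sulfone (C9 and C15 epimers) | CC1C(=O)O[C@@H]2C[C@H]1CC[C@]1(C)O[C@H]1CC(S(=O)(=O)c1ccccc1)/C(C)=C/CC[C@]2(C)O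
F11 | step 21 | C4 triethylsilyl ether of 32 | C[C@@H]1C(=O)O[C@@H]2C[C@H]1CC[C@]1(C)O[C@H]1CC/C(C)=C/CC[C@]2(C)O[Si](CC)(CC)CC
F12 | step 21 | C4 triethylsilyl ether of 33 | C[C@@H]1C(=O)O[C@@H]2C[C@H]1CC[C@]1(C)O[C@H]1CC[C@](C)(OO)/C=C/C[C@]2(C)O[Si](CC)(CC)CC
A1 | alternative 1 | macrocyclic lactone with C9 phenyl sulfone and C4 triethylsilyl ether (C9 epimers) | C[C@@H]1C(=O)O[C@@H]2C[C@H]1CC[C@]1(C)O[C@H]1CC(S(=O)(=O)c1ccccc1)/C(C)=C/CC[C@]2(C)O[Si](CC)(CC)CC
A2 | alternative 1 | open-chain lactone with C9 allylic sulfone, C4 triethylsilyl ether and C10 epoxy triflate | C[C@@H]1C(=O)O[C@H](C[C@H]1CC[C@]1(C)O[C@H]1COS(=O)(=O)C(F)(F)F)[C@](C)(CC/C=C(C)/CS(=O)(=O)c1ccccc1)O[Si](CC)(CC)CC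
A3 | alternative 2 | 14-membered (13S)-allylic alcohol with (E)-C14=C1 olefin, 3,4-acetonide and 11,12-epoxide | O[C@H]1/C=C/C[C@H]2OC(C)(C)O[C@@]2(C)CC/C=C(C)/CC[C@@H]2O[C@@]12C
A4 | alternative 2 | open-chain (E)-C14 vinyl iodide with C13 epoxy aldehyde | I/C=C/C[C@H]1OC(C)(C)O[C@@]1(C)CC/C=C(C)/CC[C@@H]1O[C@@]1(C)C=O
A5 | alternative 3 | 14-membered C3 ketone with C1 isopropenyl and C4 triethylsilyl ether | CC(=C)[C@@H]1CC[C@]2(C)O[C@H]2CC/C(C)=C/CC[C@](C)(O[Si](CC)(CC)CC)C(=O)C1
A6 | alternative 3 | 16-membered 2-methylene oxacycle, (E)-C15=C1 olefin drawn | C=C1OC/C(C)=C/CC[C@]2(C)O[C@H]2CC/C(C)=C/CC[C@]1(C)O[Si](CC)(CC)CC
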